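## Analysis of the target

The target is a flavanonol. An aromatic ring A is fused to the dihydropyranone ring C (a chroman-4-one), and ring B sits on C2. Ring A carries methoxyls at C5, C6 and C7 and a single hydrogen at C8. C3 carries a methoxyl, and ring B is a 3',5'-dihydroxy-4'-methoxyphenyl group. The two stereocentres C2 and C3 are adjacent, both R, and trans to each other (aryl and methoxyl both equatorial), which is the more stable relative arrangement.

The C2–O1 bond is benzylic and β to the C4 ketone, so base can open ring C by E1cB expulsion of the C8a phenoxide and erase C2. C3–H is α to the ketone and can epimerise. All three rings are electron-rich, and the ring B phenols are free.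

The difficulty is threefold: setting C2 absolutely, placing the C3 methoxyl without disturbing C2, and ending with five methyl ethers beside exactly two free phenols. The strategy rests on the positions of those two phenols. C3' and C5' are mirror-related and flank the C4' methoxyl. In a 4'-methoxyphenyl precursor they are C–H bonds beside a small substituent, whereas C2'–H and C6'–H lie beside the branched C2, and C8–H of ring A is enclosed by O1 and the C7 methoxyl.

## Retrosynthetic reasoning

**C3'–O and C5'–O.** Both phenolic C–O bonds of 16 are traced back to C–B bonds in the bis(boronate) 14. Oxidation of an aryl boronate is ipso-specific and can be run at neutral pH, so the phenols appear last, unprotected, and the forward step only has to spare C2 and C3.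

**C3'–B and C5'–B (key disconnection).** Both C–B bonds of 14 are cut to C–H bonds of the pentamethyl ether 11, with diboron 12 as the boron source. The cut is made here because ring B of 11 is a plain 4-methoxyphenyl group, which removes every phenol protecting group from the route. The forward reaction must borylate twice beside the C4' methoxyl and nowhere else; the steric argument above, not electronics, has to carry this.

**O–CH3 at C3.** 11 is cut to the flavanonol 10. The forward methylation must work on the neutral alcohol, since any alkoxide or enolate would threaten ring C and C3.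

**C3–O.** 10 is cut through the enol silane 8 to the flavanone 7. Oxygen is delivered to the C3=C4 enol ether from the face opposite the C2 aryl group, so C2 controls C3 and the trans relation results.

**C2–C1'.** 7 is cut to the chromone 5 and the boronic acid 6. This is the one bond whose formation creates C2, so an enantioselective conjugate arylation sets the absolute configuration in a single step from two achiral pieces.

**C2 and O1–C2 of ring C.** 5 is cut to the ortho-hydroxy acetophenone 3. The forward step adds a one-carbon unit at the formyl oxidation level to the methyl ketone and closes the pyranone through the phenol.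

**C4–C4a.** 3 is cut to the phenol 1 and an acetyl group. The two free positions of 1 are equivalent, so the acylation has no regiochemical question.

## Alternatives that were turned down

**Alternative 1:** The disconnection is O1–C8a. In the forward sense Pd(OAc)2, a bulky di-tert-butyl biaryl phosphine and Cs2CO3 couple the secondary C2 hydroxyl of an open-chain anti stereodiad with an aryl bromide at C8a, closing ring C to A1, a 2,3-trans flavan-3,4-diol carrying 3-O-methyl, 4-O-silyl and two benzyl ethers.
- For it: C2 and C3 are set on an open chain and are never exposed as an enolisable β-aryloxy ketone until the end. The ring B oxygens are carried in from the start, so their positions are beyond doubt. On this point the alternative is stronger than the chosen route.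
- Against it: the bromide sits on an electron-rich, ortho-substituted ring A, so oxidative addition is slow. The palladium alkoxide has a hydrogen at C2, so β-hydride elimination to a ketone competes with C–O reductive elimination. After A1, desilylation, oxidation of C4 next to the epimerisable C3, and double hydrogenolysis are still needed, on top of the protecting-group steps before it.
- Comparison: the chosen route offers a sequence roughly half as long with no protecting group, at the price of one demanding C–H step.

**Alternative 2:** The disconnections are O1–C8a and C4a–C5; ring A is built from a triketo ester chain. In one pot, acid condenses the C2 hydroxyl with the C8a ketone, and Mg(OMe)2 then drives a Claisen closure of C4a onto the C5 ester, with aromatisation to A2.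
- For it: it is convergent, forms two rings at once, and needs no transition metal. On convergence it is stronger than the chosen route.
- Against it: the chain holds C3 between a ketone and the C2 carbinol, so retro-aldol cleavage, epimerisation and β-elimination are all open under both the acid and the magnesium alkoxide. Several aldol and Claisen folding modes compete. A2 still has free hydroxyls at C5 and C7; the chelated C5 hydroxyl is only methylated under base strong enough to endanger C2 and C3, and debenzylation follows.
- Comparison: the chosen route builds ring A from a commercial arene with its three methyl ethers already in place and never needs a basic methylation.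

**Alternative 3:** The disconnection is C2–C3. A chiral (BINOL)AlCl Lewis acid cleaves the bond from C2 to the enol oxygen of a benzodioxine enol acetal, and the aluminium enolate carbon C3 recombines with the oxocarbenium carbon C2 (Petasis–Ferrier rearrangement) to give the flavanone A3.
- For it: a C–C bond and ring C form in one step from an easily assembled acetal, and the ring B oxygens are pre-installed. It is as strong as alternative 1 on site certainty.
- Against it: C2 must be set by a chiral counter-ion controlling the recombination of two separated fragments. The oxocarbenium ion is strongly stabilised by the para-methoxy ring B, so the ion pair is loose and facial control weak. A3 is only at the oxidation level of compound 7, so C3 oxidation, methylation and hydrogenolysis still follow.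
- Comparison: the chosen route reaches the same stage by a catalytic conjugate arylation in which the metal-bound ligand sits directly at the bond-forming centre, and it needs no deprotection.

Key step: step 7

Assumption: the sense of induction of the pyridine–oxazoline ligand on chromone 5 is taken to parallel that on β-substituted cyclohexenones, so the (R)-ligand is written for the (2S)-flavanone 7; if the addition runs the other way, the (S)-ligand is used and nothing else changes.

## Route

**Step 1**
Reactants: 1 3,4,5-trimethoxyphenol
Product: 3 1-(6-hydroxy-2,3,4-trimethoxyphenyl)ethan-1-one, via difluoroboron chelate 2 (not isolated)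
Conditions: AcOH, BF3·OEt2, 90 °C; then H2O/EtOH, 80 °C
Reagents that add atoms: acetic acid, CC(=O)O
Why: Friedel–Crafts C-acylation of the phenol (through the aryl acetate and a Fries-type shift) can only reach the two equivalent free positions ortho to the hydroxyl. The product is held as its difluoroboron chelate 2, which blocks a second acylation, and hydrolysis frees the ortho-hydroxy ketone.

**Step 2**
Reactants: 3 1-(6-hydroxy-2,3,4-trimethoxyphenyl)ethan-1-one
Product: 5 5,6,7-trimethoxy-4H-chromen-4-one, via enaminone 4 (not isolated)
Conditions: Me2NCH(OMe)2, toluene, 100 °C; then conc. HCl, CH2Cl2, 40 °C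
Reagents that add atoms: N,N-dimethylformamide dimethyl acetal, COC(OC)N(C)C
Why: Condensation of the methyl ketone with the formamide acetal gives enaminone 4. Acid then lets the phenol add to the β-carbon and dimethylamine leave (addition–elimination), closing the pyranone ring of the chromone.

**Step 3**
Reactants: 5 5,6,7-trimethoxy-4H-chromen-4-one; 6 4-methoxyphenylboronic acid
Product: 7 (2S)-5,6,7-trimethoxy-2-(4-methoxyphenyl)chroman-4-one
Conditions: Pd(OCOCF3)2 (5 mol%), (R)-4-tert-butyl-2-(pyridin-2-yl)-4,5-dihydrooxazole (6 mol%), NH4PF6 (30 mol%), H2O (5 equiv), ClCH2CH2Cl, 60 °C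
Reagents that add atoms: none
Why: Asymmetric conjugate addition of an arylboronic acid to a chromone under cationic divalent palladium: transmetalation gives an aryl palladium species, enantioselective insertion of C2=C3 sets C2, and protonolysis of the palladium enolate releases the flavanone. The tert-butyl group of the ligand selects the enone face, and the base-free, mildly acidic medium avoids retro-oxa-Michael racemisation.

**Step 4**
Reactants: 7 (2S)-5,6,7-trimethoxy-2-(4-methoxyphenyl)chroman-4-one
Product: 8 (2S)-5,6,7-trimethoxy-2-(4-methoxyphenyl)-4-(trimethylsilyloxy)-2H-chromene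
Conditions: TMSOTf, Et3N, CH2Cl2, 0 °C
Reagents that add atoms: trimethylsilyl trifluoromethanesulfonate, C[Si](C)(C)OS(=O)(=O)C(F)(F)F
Why: Soft enolisation (silyl activation of the carbonyl, amine deprotonation at C3) gives the only possible enol silane without a free enolate that could expel the C8a phenoxide, so C2 is untouched.

**Step 5**
Reactants: 8 (2S)-5,6,7-trimethoxy-2-(4-methoxyphenyl)-4-(trimethylsilyloxy)-2H-chromene
Product: 10 (2R,3R)-3-hydroxy-5,6,7-trimethoxy-2-(4-methoxyphenyl)chroman-4-one, via silyloxy epoxide 9 (not isolated)
Conditions: DMDO, acetone/CH2Cl2, −40 to 0 °C; then 1 M HCl, THF, 0 °C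
Reagents that add atoms: dimethyldioxirane, CC1(C)OO1
Why: Rubottom oxidation: the dioxirane epoxidises the electron-rich enol ether on the face opposite the C2 aryl group, and hydrolysis of the silyloxy epoxide 9 gives the ketone with the C3–O bond retained. The new centre is therefore trans to the aryl group (3R), which is also the more stable diastereomer.

**Step 6**
Reactants: 10 (2R,3R)-3-hydroxy-5,6,7-trimethoxy-2-(4-methoxyphenyl)chroman-4-one
Product: 11 (2R,3R)-3,5,6,7-tetramethoxy-2-(4-methoxyphenyl)chroman-4-one
Conditions: Me3OBF4, 1,8-bis(dimethylamino)naphthalene, 4 Å MS, CH2Cl2, 0 °C to rt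
Reagents that add atoms: trimethyloxonium tetrafluoroborate, C[O+](C)C.F[B-](F)(F)F
Why: Meerwein methylation: the oxonium salt alkylates the neutral hydroxyl and a hindered, non-nucleophilic amine takes up the proton. No alkoxide or enolate forms, so C3 cannot epimerise and ring C cannot open.

**Step 7**
Reactants: 11 (2R,3R)-3,5,6,7-tetramethoxy-2-(4-methoxyphenyl)chroman-4-one; 12 bis(pinacolato)diboron
Product: 14 (2R,3R)-3,5,6,7-tetramethoxy-2-[4-methoxy-3,5-bis(4,4,5,5-tetramethyl-1,3,2-dioxaborolan-2-yl)phenyl]chroman-4-one, via 3'-monoboronate 13 (not isolated)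
Conditions: [Ir(OMe)(cod)]2 (3 mol%), 3,4,7,8-tetramethyl-1,10-phenanthroline (6 mol%), 12 (3 equiv), THF, 80 °C, sealed tube
Reagents that add atoms: none
Why: The precatalyst, the phenanthroline and 12 form a trivalent iridium tris(boryl) complex that cleaves an aryl C–H bond and reductively eliminates the aryl boronate; 12 restores the tris(boryl) complex and pinacolborane is released. The closest known reaction type is the sterically governed iridium-catalysed C–H borylation of arenes, including borylation beside the methoxyl of para-disubstituted anisoles. No ring closes and no stereocentre is formed. The step needs C3' and C5' to react in preference to C2', C6' and C8. C2'–H and C6'–H are shielded by the branched C2, and C8–H has two ortho substituents (O1 and the C7 methoxyl), a pattern this catalyst does not touch. The first borylation gives 13 readily because the C4' methoxyl can turn its methyl away from the reacting C–H bond. The second is slower, since that methyl must leave the ring plane or face the first boryl group; hence the excess of 12 and the phenanthroline ligand, chosen for catalyst lifetime. The C4 carbonyl is a hindered aryl ketone deactivated by three donor oxygens, so reduction by pinacolborane should be slow. The medium contains neither acid nor base, so C2 and C3 are not at risk.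

**Step 8**
Reactants: 14 (2R,3R)-3,5,6,7-tetramethoxy-2-[4-methoxy-3,5-bis(4,4,5,5-tetramethyl-1,3,2-dioxaborolan-2-yl)phenyl]chroman-4-one
Product: 16 (2R,3R)-2-(3,5-dihydroxy-4-methoxyphenyl)-3,5,6,7-tetramethoxychroman-4-one, via monophenol monoboronate 15 (not isolated)
Conditions: 30% aq. H2O2, pH 7 phosphate buffer, THF, 0 °C to rt
Reagents that add atoms: hydrogen peroxide, OO
Why: Peroxide adds to boron and the aryl group shifts from boron to oxygen (ipso-specific 1,2-migration) at each C–B bond in turn; the aryl borates hydrolyse in the buffer to the phenols. Neutral pH is chosen because an alkaline oxidant such as NaBO3 (about pH 10) would deprotonate the new phenols and expose C2 and C3 to ring opening and epimerisation.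

## Compound list

1 | 3,4,5-trimethoxyphenol | COc1cc(O)cc(OC)c1OC | starting material
2 | difluoroboron chelate of 3 (2,2-difluoro-5,6,7-trimethoxy-4-methyl-1,3,2-benzodioxaborinine, boron bridging the phenolate and ketone oxygens) | CC1=[O+][B-](F)(F)Oc2cc(OC)c(OC)c(OC)c21 | intermediate
3 | 1-(6-hydroxy-2,3,4-trimethoxyphenyl)ethan-1-one | CC(=O)c1c(O)cc(OC)c(OC)c1OC | intermediate
4 | (E)-3-(dimethylamino)-1-(6-hydroxy-2,3,4-trimethoxyphenyl)prop-2-en-1-one | CN(C)/C=C/C(=O)c1c(O)cc(OC)c(OC)c1OC | intermediate
5 | 5,6,7-trimethoxy-4H-chromen-4-one | COc1cc2occc(=O)c2c(OC)c1OC | intermediate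
6 | 4-methoxyphenylboronic acid | COc1ccc(B(O)O)cc1 | starting material
7 | (2S)-5,6,7-trimethoxy-2-(4-methoxyphenyl)chroman-4-one | COc1cc2c(c(OC)c1OC)C(=O)C[C@@H](c1ccc(OC)cc1)O2 | intermediate
8 | (2S)-5,6,7-trimethoxy-2-(4-methoxyphenyl)-4-(trimethylsilyloxy)-2H-chromene | COc1cc2c(c(OC)c1OC)C(O[Si](C)(C)C)=C[C@@H](c1ccc(OC)cc1)O2 | intermediate
9 | (2R,3R,4R)-3,4-epoxy-5,6,7-trimethoxy-2-(4-methoxyphenyl)-4-(trimethylsilyloxy)chromane (oxirane oxygen anti to the C2 aryl group) | COc1cc2c(c(OC)c1OC)[C@]1(O[Si](C)(C)C)O[C@@H]1[C@@H](c1ccc(OC)cc1)O2 | intermediate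
10 | (2R,3R)-3-hydroxy-5,6,7-trimethoxy-2-(4-methoxyphenyl)chroman-4-one | COc1cc2c(c(OC)c1OC)C(=O)[C@H](O)[C@@H](c1ccc(OC)cc1)O2 | intermediate
11 | (2R,3R)-3,5,6,7-tetramethoxy-2-(4-methoxyphenyl)chroman-4-one | COc1cc2c(c(OC)c1OC)C(=O)[C@H](OC)[C@@H](c1ccc(OC)cc1)O2 | intermediate
12 | bis(pinacolato)diboron | CC1(C)OB(B2OC(C)(C)C(C)(C)O2)OC1(C)C | starting material
13 | (2R,3R)-3,5,6,7-tetramethoxy-2-[4-methoxy-3-(4,4,5,5-tetramethyl-1,3,2-dioxaborolan-2-yl)phenyl]chroman-4-one | COc1cc2c(c(OC)c1OC)C(=O)[C@H](OC)[C@@H](c1ccc(OC)c(B3OC(C)(C)C(C)(C)O3)c1)O2 | intermediate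
14 | (2R,3R)-3,5,6,7-tetramethoxy-2-[4-methoxy-3,5-bis(4,4,5,5-tetramethyl-1,3,2-dioxaborolan-2-yl)phenyl]chroman-4-one | COc1cc2c(c(OC)c1OC)C(=O)[C@H](OC)[C@@H](c1cc(B3OC(C)(C)C(C)(C)O3)c(OC)c(B3OC(C)(C)C(C)(C)O3)c1)O2 | intermediate
15 | (2R,3R)-2-[3-hydroxy-4-methoxy-5-(4,4,5,5-tetramethyl-1,3,2-dioxaborolan-2-yl)phenyl]-3,5,6,7-tetramethoxychroman-4-one | COc1cc2c(c(OC)c1OC)C(=O)[C@H](OC)[C@@H](c1cc(O)c(OC)c(B3OC(C)(C)C(C)(C)O3)c1)O2 | intermediate
16 | (2R,3R)-2-(3,5-dihydroxy-4-methoxyphenyl)-3,5,6,7-tetramethoxychroman-4-one | COc1cc2c(c(OC)c1OC)C(=O)[C@H](OC)[C@@H](c1cc(O)c(OC)c(O)c1)O2 | target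

## Step count and least certain steps

Total step count: 8. Longest linear sequence: 8 steps (1 to 16); compounds 6 and 12 are purchased.

**Step 7 (key step).** The most likely failure is that borylation stalls after the first C–B bond: once C3' carries a boryl group, the methyl of the C4' methoxyl turns toward C5'–H, and the catalyst may decay before the slower second turnover. Slow reduction of the ketone by accumulated pinacolborane is a second possibility.

The fallback installs the C–B bonds from pre-placed C–Cl bonds, so site fidelity no longer depends on C–H selectivity. It sets out from chromone 5 and returns at 14.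
- Compound 5 is arylated under the conditions of step 3 with (3,5-dichloro-4-methoxyphenyl)boronic acid F1 (aryl chlorides are inert to divalent palladium), giving (2S)-2-(3,5-dichloro-4-methoxyphenyl)-5,6,7-trimethoxychroman-4-one F2.
- As in steps 4 to 6, F2 is carried through the enol silane (2S)-2-(3,5-dichloro-4-methoxyphenyl)-5,6,7-trimethoxy-4-(trimethylsilyloxy)-2H-chromene F3, its transient anti 3,4-epoxide F4, the flavanonol (2R,3R)-2-(3,5-dichloro-4-methoxyphenyl)-3-hydroxy-5,6,7-trimethoxychroman-4-one F5, and the methyl ether (2R,3R)-2-(3,5-dichloro-4-methoxyphenyl)-3,5,6,7-tetramethoxychroman-4-one F6.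
- Twofold Miyaura borylation of F6 (Pd(OAc)2, 2-dicyclohexylphosphino-2',4',6'-triisopropylbiphenyl, 12, KOAc, dioxane, 90 °C) then gives 14. The weak acetate base at this temperature is the residual concern.

**Step 3.** Turnover may be poor because three donor methoxyls and the peri C5 substituent make C2 of the chromone a weak acceptor; the electron-rich boronic acid 6 may be lost to protodeboronation or homocoupling; and enantioselectivity may erode.

The fallback makes the C3–O bond by nucleophilic epoxidation of an enone and closes ring C afterwards. It sets out from 3 and returns at 10, bypassing steps 3 to 5.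
- Compound 3 is protected (MOMCl, NaH, DMF) as 1-[2,3,4-trimethoxy-6-(methoxymethoxy)phenyl]ethan-1-one F7.
- Claisen–Schmidt condensation with 4-methoxybenzaldehyde (KOH, EtOH) gives (E)-3-(4-methoxyphenyl)-1-[2,3,4-trimethoxy-6-(methoxymethoxy)phenyl]prop-2-en-1-one F8.
- Juliá–Colonna epoxidation (poly-L-leucine, urea–H2O2, DBU, THF) gives [(2R,3S)-3-(4-methoxyphenyl)oxiran-2-yl][2,3,4-trimethoxy-6-(methoxymethoxy)phenyl]methanone F9.
- HCl in MeOH at 40 °C removes the acetal to give (6-hydroxy-2,3,4-trimethoxyphenyl)[(2R,3S)-3-(4-methoxyphenyl)oxiran-2-yl]methanone F10. Its phenol opens the epoxide at the benzylic carbon in the 6-endo mode with the C3 oxygen configuration retained, giving 10; any cis isomer is a separable diastereomer.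

**Step 5 (with step 4).** The benzylic C2–O1 bond, activated by the para-methoxy ring B, may ionise under the silyl triflate or during acidic collapse of 9, with loss of configuration at C2. The dioxirane may also attack the electron-rich rings, and facial selectivity may be incomplete.

The fallback replaces epoxidation and acid by an acid-free syn-dihydroxylation with a bulkier oxidant. It sets out from 8 and returns at 10. OsO4 (catalytic) with N-methylmorpholine N-oxide in acetone/H2O at 0 °C should add anti to the C2 aryl group and give the cis-3,4-diol mono-silyl hemiketal (2,3-trans-3-hydroxy-4-(trimethylsilyloxy)flavan-4-ol) F11, which loses trimethylsilanol spontaneously to give 10.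

**Step 6.** The hydroxyl is hindered and hydrogen-bonded to the C4 carbonyl, so alkylation may stall, and a long reaction time invites epimerisation at C3.

The fallback forms the methyl ether at the C4 alcohol oxidation level, where neither C2–H nor C3–H is acidic. It sets out from 7 and returns at 11.
- TBSOTf and Et3N give the enol silane (2S)-4-(tert-butyldimethylsilyloxy)-5,6,7-trimethoxy-2-(4-methoxyphenyl)-2H-chromene F12.
- Hydroboration–oxidation (BH3·THF, 0 °C; then H2O2, NaOH) places boron, then oxygen, at C3 anti to the aryl group, giving the 2,3-trans-3,4-trans 4-O-silyl flavan-3-ol F13.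
- The now ordinary secondary alcohol is methylated under forcing conditions (MeOTf, 2,6-di-tert-butyl-4-methylpyridine, CH2Cl2, 40 °C) to the 3-O-methyl 4-O-silyl flavan F14.
- Bu4NF in THF gives the 2,3-trans-3,4-trans 3-methoxyflavan-4-ol F15, and buffered Dess–Martin oxidation (NaHCO3, CH2Cl2) restores the ketone of 11.

## Further compounds

F1 | step 7 | (3,5-dichloro-4-methoxyphenyl)boronic acid | COc1c(Cl)cc(B(O)O)cc1Cl
F2 | step 7 | (2S)-2-(3,5-dichloro-4-methoxyphenyl)-5,6,7-trimethoxychroman-4-one | COc1cc2c(c(OC)c1OC)C(=O)C[C@@H](c1cc(Cl)c(OC)c(Cl)c1)O2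
F3 | step 7 | (2S)-2-(3,5-dichloro-4-methoxyphenyl)-5,6,7-trimethoxy-4-(trimethylsilyloxy)-2H-chromene | COc1cc2c(c(OC)c1OC)C(O[Si](C)(C)C)=C[C@@H](c1cc(Cl)c(OC)c(Cl)c1)O2
F4 | step 7 | (2R,3R,4R)-2-(3,5-dichloro-4-methoxyphenyl)-3,4-epoxy-5,6,7-trimethoxy-4-(trimethylsilyloxy)chromane (oxirane oxygen anti to the C2 aryl group) | COc1cc2c(c(OC)c1OC)[C@]1(O[Si](C)(C)C)O[C@@H]1[C@@H](c1cc(Cl)c(OC)c(Cl)c1)O2
F5 | step 7 | (2R,3R)-2-(3,5-dichloro-4-methoxyphenyl)-3-hydroxy-5,6,7-trimethoxychroman-4-one | COc1cc2c(c(OC)c1OC)C(=O)[C@H](O)[C@@H](c1cc(Cl)c(OC)c(Cl)c1)O2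
F6 | step 7 | (2R,3R)-2-(3,5-dichloro-4-methoxyphenyl)-3,5,6,7-tetramethoxychroman-4-one | COc1cc2c(c(OC)c1OC)C(=O)[C@H](OC)[C@@H](c1cc(Cl)c(OC)c(Cl)c1)O2
F7 | step 3 | 1-[2,3,4-trimethoxy-6-(methoxymethoxy)phenyl]ethan-1-one | CC(=O)c1c(OCOC)cc(OC)c(OC)c1OC
F8 | step 3 | (E)-3-(4-methoxyphenyl)-1-[2,3,4-trimethoxy-6-(methoxymethoxy)phenyl]prop-2-en-1-one | COCOc1cc(OC)c(OC)c(OC)c1C(=O)/C=C/c1ccc(OC)cc1
F9 | step 3 | [(2R,3S)-3-(4-methoxyphenyl)oxiran-2-yl][2,3,4-trimethoxy-6-(methoxymethoxy)phenyl]methanone | COCOc1cc(OC)c(OC)c(OC)c1C(=O)[C@@H]1O[C@H]1c1ccc(OC)cc1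
F10 | step 3 | (6-hydroxy-2,3,4-trimethoxyphenyl)[(2R,3S)-3-(4-methoxyphenyl)oxiran-2-yl]methanone | COc1ccc(cc1)[C@@H]1O[C@H]1C(=O)c1c(O)cc(OC)c(OC)c1OC
F11 | step 5 | 2,3-trans-3,4-cis-3-hydroxy-5,6,7-trimethoxy-2-(4-methoxyphenyl)-4-(trimethylsilyloxy)chroman-4-ol (configuration at C2 and C3 as in 10) | COc1cc2c(c(OC)c1OC)[C@@](O)(O[Si](C)(C)C)[C@H](O)[C@@H](c1ccc(OC)cc1)O2
F12 | step 6 | (2S)-4-(tert-butyldimethylsilyloxy)-5,6,7-trimethoxy-2-(4-methoxyphenyl)-2H-chromene | COc1cc2c(c(OC)c1OC)C(O[Si](C)(C)C(C)(C)C)=C[C@@H](c1ccc(OC)cc1)O2
F13 | step 6 | 2,3-trans-3,4-trans-4-(tert-butyldimethylsilyloxy)-5,6,7-trimethoxy-2-(4-methoxyphenyl)chroman-3-ol (configuration at C2 and C3 as in 10) | COc1cc2c(c(OC)c1OC)[C@@H](O[Si](C)(C)C(C)(C)C)[C@H](O)[C@@H](c1ccc(OC)cc1)O2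
F14 | step 6 | 2,3-trans-3,4-trans-4-(tert-butyldimethylsilyloxy)-3,5,6,7-tetramethoxy-2-(4-methoxyphenyl)chromane (configuration at C2 and C3 as in 11) | COc1cc2c(c(OC)c1OC)[C@@H](O[Si](C)(C)C(C)(C)C)[C@H](OC)[C@@H](c1ccc(OC)cc1)O2
F15 | step 6 | 2,3-trans-3,4-trans-3,5,6,7-tetramethoxy-2-(4-methoxyphenyl)chroman-4-ol (configuration at C2 and C3 as in 11) | COc1cc2c(c(OC)c1OC)[C@@H](O)[C@H](OC)[C@@H](c1ccc(OC)cc1)O2
A1 | alternative 1 | 2,3-trans flavan-3,4-diol derivative: 3-O-methyl, 4-O-tert-butyldimethylsilyl, 3',5'-di-O-benzyl, ring A 5,6,7-trimethoxy, ring B 4'-methoxy | COc1cc2c(c(OC)c1OC)[C@@H](O[Si](C)(C)C(C)(C)C)[C@H](OC)[C@@H](c1cc(OCc3ccccc3)c(OC)c(OCc3ccccc3)c1)O2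
A2 | alternative 2 | (2R,3R)-2-[3,5-bis(benzyloxy)-4-methoxyphenyl]-5,7-dihydroxy-3,6-dimethoxychroman-4-one | Oc1cc2c(c(O)c1OC)C(=O)[C@H](OC)[C@@H](c1cc(OCc3ccccc3)c(OC)c(OCc3ccccc3)c1)O2
A3 | alternative 3 | (2S)-2-[3,5-bis(benzyloxy)-4-methoxyphenyl]-5,6,7-trimethoxychroman-4-one | COc1cc2c(c(OC)c1OC)C(=O)C[C@@H](c1cc(OCc3ccccc3)c(OC)c(OCc3ccccc3)c1)O2
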